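All runs are calculated with made-up constants, and the scatter is random.

West runs 2.50 times as long as eta's last reading, on the same charges of electrophile and nucleophile but with more solid base, so the question is how long eta's pace lasts.

| setting | eta | west | north |
|---|---|---|---|
| electrophile | 20 mM | 20 mM | 20 mM |
| nucleophile | 30 mM | 30.0 mM | 45.0 mM |
| solid base | 11 mM | 16.0 mM | 16.0 mM |
| remark | run made earlier |  |  |
| time |  | 50 min | 50 min |

eta run (percent of the electrophile charged)

| time / min | electrophile / % | product / % |
|---|---|---|
| 4.00 | 86 | 7 |
| 8.00 | 73 | 17 |
| 12.0 | 65 | 18 |
| 20.0 | 49 | 27 |

(standard deviation of a reading: 1.5 percentage points)

- solid base is a solid; its amount is given per volume of the solution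
- the earlier runs were read with a standard deviation of 1.5 percentage points
- at the start none of the solid base is in solution
- a reading or a percentage of product counts all its forms, free or not
- what has gone from electrophile into another species counts as reacted, even if it can come back
- no earlier run changes the charge of solid base; that part of a forecast is a guess
- a reading of electrophile is of its free form alone

1. part of the electrophile that has reacted at the end, west
2. part of the electrophile that has reacted at the end, north
3. what raising the concentration of nucleophile from its lowest to its highest value here does to the part of the electrophile that has reacted (changes below 5 percentage points count as none) (it rises / it falls / no change)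

I reckon with f, the fraction of electrophile left. I take the rate as κ[electrophile][nucleophile], an order no run has tested. Dividing by [electrophile] removes the first slowing, so ln(1/f) climbs at the pace κ[nucleophile], a pseudo-first-order constant that falls with g, the fraction of nucleophile left. No run reads nucleophile, so I guess that one goes per electrophile lost, and that the extra solid base leaves the rate alone. The ratio g/f then grows exponentially:

ln(g/f) = κ × (charged nucleophile − charged electrophile) × t

reacted = (R − 1) / (R − a), where R = g/f and a = charged electrophile / charged nucleophile

Eta's last reading has f = 49% and g = 66.0%, which gives the loss constant κ 1.49 /M/min, a reading with that reading's scatter.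

West: pace at the start 0.0447 /min; R = 2.11; reacted 76.8%; pace at the end down to 48.8% of its start.

North: pace at the start 0.0670 /min; R = 6.43; reacted 90.7%.

So I expect a rise of 14 percentage points, beyond the margin of 5 points.

The forecast, at 85% for west and 93% for north, stands above my figures, and of the part reacted it says it rises, in its words “probably rises, though weakly determined”. West gives 74.1% and north 86.6%; of the part reacted, the two flasks say it rises, by 12 points.

    2 electrophile → homo dimer (k = 9.30 × 10⁻⁵ /M/s)
    electrophile + nucleophile → acid set free + product (k = 0.0120 /M/s)
    solid base ⇌ free base, rate k3*(cs3 - [free base]) while solid is left; crystals form when [free base] > cs3 (solubility = 16.0 mM, k = 0.00120 /s)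
    acid set free + free base ⇌ salt of the base (K = 17000 /M, k = 0.430 /M/s)
    electrophile + product ⇌ idle adduct, settled at all times (K = 2100 /M)
    nucleophile + acid set free ⇌ protonated nucleophile, settled at all times (K = 26000 /M)

West ends with 49.3% of its nucleophile free, beside the 48.8% I reckoned. Taking κ = 1.49 /M/min to north read at 20 min, R = 2.11 and I get 66.6% reacted; that flask stands at 64.2%.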